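The runs are calculated for an exercise, noise included.

**3 questions.** I had 3 questions and 2 earlier runs, and those runs do not show the number of chains.

the same everywhere: free monomer 0.20 M (fed, over 25 h)

| flask | initiator | remark | time |
|---|---|---|---|
| beta | 2.8 mM | run made earlier; the fed solution adds 0.25 times the starting volume |  |
| gamma | 16 mM | run made earlier; the fed solution adds 0.25 times the starting volume |  |
| Thursday's | 5.0 mM | the fed solution adds 0.25 times the starting volume | 10 d |
| Tuesday's | 20 mM | the fed solution adds 0.25 times the starting volume | 10 d |

- beta (time / d: monomer in chains / %, free monomer / %): 1.67: 72.4, 28.1; 4.00: 95.1, 4.5; 5.00: 96.3, 3.7; 8.00: 96.9, 2.3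
- gamma (time / d: monomer in chains / %, free monomer / %): 0.833: 57.3, 23.4; 2.50: 97.9, 0.2; 5.00: 94.8, 0; 8.00: 95.2, 0

(scatter of a reading: 0.5 percentage points)

- charges are per starting volume, the dose included; the dosed solution carries all of it
- the average divides the monomer in chains by the number of chains begun, living and dead together
- the numbers in the tables scatter by 0.5 percentage points (one standard deviation)
- the earlier runs do not show the number of chains; that part of a forecast is a guess
- percentages count the whole charge, also what has not yet gone in

* which of the two ends with the longer chains by the average number of monomer units in a chain (chains begun, living or dead) ("neither" if they lie within 10%) (Thursday's / Tuesday's / neither)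
* average number of monomer units in a chain (chains begun, living or dead) at the end, Thursday's
* average number of monomer units in a chain (chains begun, living or dead) at the end, Tuesday's

**The floor.** Write n for the average length (the number average): monomer in chains over chains begun. I allowed at most one chain per initiator, so n cannot fall below monomer in chains over initiator charged. Beta's last reading, 96.9%, applied to Thursday's gave a floor of 38.8.

**The ceiling.** Gamma's columns stopped adding up. At 5.00 d and 8.00 d, with free monomer at 0%, the average gap g, the share of the charge in neither column, was 5.00%. I read each lost unit as one ended chain, and an ended chain was begun. So on that reading n stays below the gap ceiling, monomer in chains over g, 19.0 for gamma.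

**The bracket.** Tuesday's has more initiator than gamma, so I took gamma's gap as its least value: ceiling 19.0, and with that gap a floor near 9.50. I committed to Tuesday's near its ceiling, since gamma's monomer in chains held at 94.8% and 95.2%, which I read as chains no longer ending. For Thursday's I assumed that gamma's 0.625 ended chains per initiator charged was a lower limit, which gave a ceiling of 62.0. Thursday's floor stood above Tuesday's ceiling, so I expected Thursday's to be longer.

**The forecast.** It said Thursday's, with 39 and 9.4: “Assuming one chain per initiator, which is a guess”. Both numbers stand at my floors. For Tuesday's I part from it.

**The result.** Thursday's ended longer, 45.0 against 17.3, each inside its bracket.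

    free monomer + living end → monomer in chains + living end, rate k1*[living end]*[free monomer] (k = 0.00940 L mol⁻¹ s⁻¹)
    free monomer + initiator → living end + monomer in chains (k = 2.20 × 10⁻⁴ L mol⁻¹ s⁻¹)
    living end + monomer in chains → dead end (k = 4.30 × 10⁻⁵ L mol⁻¹ s⁻¹)

At 10.0 d Tuesday's held 4.85 × 10⁻⁵ M of living end beside dead end at 5.43%. Its own gap gives a ceiling of 17.4, close to the result, and 17.3 lies under gamma's 19.0.

**A neighbour.** Thursday's recipe with 0.0085 M of initiator ends with 96.8% in chains and dead end at 3.13%, so the ceiling is 30.9. The computed length is 30.7.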